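**Plan**

- Retrosynthesis (chromane numbering) cuts, in this order: the aryl methoxymethyl ether, the C8–C(=O) bond between ring A and the enone chain, the C4–H bond made by opening a C3–C4 epoxide (back to the C3=C4 alkene of a 2H-chromene), and finally the C4–C4a and O1–C2 bonds of ring B together.
- Forward, ring B is annulated onto ring A first, as a 2H-chromene, from 2-bromo-5-methoxyphenol and prenal; the alkene is then converted into the (3R)-alcohol, and the cinnamoyl chain with ring C is attached last.
- Enabling feature: the phenol unit O1–C8a–C4a(H) of ring A, whose only free ortho carbon C4a lies between O1 and the C5 methoxy group. With the enal it gives the 1-oxatriene O1=C8a–C4a=C4–C3=C2, which closes ring B by 6π electrocyclisation onto the gem-dimethyl terminus C2.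
- Helpers: bromine at C8 blocks the second ortho position and later becomes the handle for the acyl chain; phenylboronic acid supplies a temporary dioxaborinine ring that tethers the aldehyde to C4a; the chromene oxidation level is corrected by epoxidation and hydride opening.
- Stereochemistry: C3 (R) is set by catalyst control in a Jacobsen epoxidation of the C3=C4 alkene and is kept because hydride opens only the C4–O bond; the E alkene comes from a Horner–Wadsworth–Emmons reaction.

Key step: step 1

Assumption: the facial sense of the manganese salen epoxidation is taken to follow that of other 2,2-dimethyl-2H-chromenes, so the (R,R)-catalyst should give the (3R,4R)-epoxide.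

**Route**

Step 1
Reactants: 1 2-bromo-5-methoxyphenol; 2 3-methylbut-2-enal (prenal)
Product: 5 8-bromo-5-methoxy-2,2-dimethyl-2H-chromene, via benzodioxaborinine 3 (not isolated), via ortho-quinone methide 4 (not isolated)
Conditions: PhB(OH)2 (1.1 equiv), AcOH, toluene, reflux, Dean–Stark trap
Reagents that add atoms: none
Why: Phenylboronic acid condenses with the hydroxyl of 1 and the aldehyde of 2, so that the boron-bound, Lewis-acid-activated carbonyl carbon is delivered intramolecularly to the only free ortho carbon (the future C4a, between hydroxyl and methoxy), which forms the C4–C4a bond and closes the temporary dioxaborinine ring of 3 by templated ortho-hydroxyalkylation. Thermal retro-[4+2] cycloreversion of 3 expels the PhB=O fragment and leaves the ortho-quinone methide 4, a 1-oxatriene (O1=C8a–C4a=C4–C3=C2). Ring B then closes by thermal disrotatory oxa-6π electrocyclisation of 4, which forms the O1–C2 bond and is driven by rearomatisation of ring A. The closest known reaction type is the phenylboronic acid-mediated chromenylation of phenols with enals, a templated condensation and electrocyclisation sequence (formal [3+3] annulation). No stereocentre arises because C2 carries two methyl groups, so no control element is needed. The step needs site selectivity (ortho over para carbon, and 1,2- over 1,4-addition to the enal), secured by the bromine that blocks the second ortho position, by the boron tether that reaches only an ortho carbon, and by the activation of that carbon by both flanking oxygen substituents.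

Step 2
Reactants: 5 8-bromo-5-methoxy-2,2-dimethyl-2H-chromene
Product: 6 (3R,4R)-8-bromo-3,4-epoxy-5-methoxy-2,2-dimethylchromane
Conditions: (R,R)-N,N'-bis(3,5-di-tert-butylsalicylidene)-1,2-cyclohexanediaminomanganese chloride (4 mol%), NaOCl (aq, pH 11.3), 4-phenylpyridine N-oxide (20 mol%), CH2Cl2, 0 °C
Reagents that add atoms: sodium hypochlorite, [Na+].[O-]Cl
Why: Jacobsen epoxidation, for which the cis-disubstituted, aryl-conjugated C3=C4 alkene of a 2,2-dimethyl-2H-chromene is the privileged substrate class; the (R,R)-salen manganese oxo species should deliver oxygen to the face that gives the (3R,4R)-epoxide, so C3 is set by catalyst control.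

Step 3
Reactants: 6 (3R,4R)-8-bromo-3,4-epoxy-5-methoxy-2,2-dimethylchromane
Product: 7 (3R)-8-bromo-5-methoxy-2,2-dimethyl-3,4-dihydro-2H-chromen-3-ol
Conditions: LiAlH4, THF, 0 °C to rt; then H2O, NaOH (aq)
Reagents that add atoms: none
Why: Regioselective SN2 hydride opening of an epoxide, in which hydride should attack the benzylic C4 because C3 is shielded by the adjacent quaternary C2; the C3–O bond is not touched, so the R configuration is kept, and the aryl bromide is inert to LiAlH4 at this temperature.

Step 4
Reactants: 8 4-(methoxymethoxy)benzaldehyde; 9 diethyl {2-[methoxy(methyl)amino]-2-oxoethyl}phosphonate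
Product: 10 (2E)-N-methoxy-3-[4-(methoxymethoxy)phenyl]-N-methylprop-2-enamide
Conditions: NaH, THF, 0 °C to rt
Reagents that add atoms: none
Why: Horner–Wadsworth–Emmons olefination, in which the amide-stabilised phosphonate anion adds reversibly to the aldehyde and the anti oxaphosphetane collapses to the E alkene.

Step 5
Reactants: 7 (3R)-8-bromo-5-methoxy-2,2-dimethyl-3,4-dihydro-2H-chromen-3-ol; 10 (2E)-N-methoxy-3-[4-(methoxymethoxy)phenyl]-N-methylprop-2-enamide
Product: 13 (2E)-1-[(3R)-3-hydroxy-5-methoxy-2,2-dimethyl-3,4-dihydro-2H-chromen-8-yl]-3-[4-(methoxymethoxy)phenyl]prop-2-en-1-one, via dilithio species 11 (not isolated), via tetrahedral adduct 12 (not isolated)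
Conditions: n-BuLi (1.05 equiv), THF, −78 °C; t-BuLi (2.1 equiv), −78 °C; then 10, −78 to 0 °C; NH4Cl (aq)
Reagents that add atoms: none
Why: Bromine–lithium exchange followed by a Weinreb ketone synthesis: after deprotonation of the hydroxyl, the bromine (its blocking role over) is exchanged to give aryllithium 11, which should add 1,2 to the amide carbonyl of 10 to give the chelated adduct 12 that releases the E enone only on quench, so over-addition is avoided and C3 is unaffected.

Step 6
Reactants: 13 (2E)-1-[(3R)-3-hydroxy-5-methoxy-2,2-dimethyl-3,4-dihydro-2H-chromen-8-yl]-3-[4-(methoxymethoxy)phenyl]prop-2-en-1-one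
Product: 14 (2E)-1-[(3R)-3-hydroxy-5-methoxy-2,2-dimethyl-3,4-dihydro-2H-chromen-8-yl]-3-(4-hydroxyphenyl)prop-2-en-1-one
Conditions: HCl (1.25 M in MeOH), rt to 40 °C
Reagents that add atoms: none
Why: Acid-catalysed acetal exchange with methanol removes the phenolic methoxymethyl group, while the tertiary alkyl aryl ether of ring B, the secondary alcohol and the E enone (which has no ortho hydroxyl for flavanone closure) should be stable.

**Compound list**

1 | 2-bromo-5-methoxyphenol | COc1ccc(Br)c(O)c1 | starting material
2 | 3-methylbut-2-enal (prenal) | CC(C)=CC=O | starting material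
3 | rac-8-bromo-5-methoxy-4-(2-methylprop-1-en-1-yl)-2-phenyl-4H-1,3,2-benzodioxaborinine (not isolated) | COc1ccc(Br)c2c1C(C=C(C)C)OB(c3ccccc3)O2 | intermediate
4 | (6Z)-2-bromo-5-methoxy-6-(3-methylbut-2-en-1-ylidene)cyclohexa-2,4-dien-1-one, the ortho-quinone methide (not isolated) | COC1=CC=C(Br)C(=O)/C1=C\C=C(C)C | intermediate
5 | 8-bromo-5-methoxy-2,2-dimethyl-2H-chromene | COc1ccc(Br)c2c1C=CC(C)(C)O2 | intermediate
6 | (3R,4R)-8-bromo-3,4-epoxy-5-methoxy-2,2-dimethylchromane, i.e. (1aR,7bR)-4-bromo-7-methoxy-2,2-dimethyl-1a,7b-dihydro-2H-oxireno[2,3-c]chromene | COc1ccc(Br)c2c1[C@H]3O[C@H]3C(C)(C)O2 | intermediate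
7 | (3R)-8-bromo-5-methoxy-2,2-dimethyl-3,4-dihydro-2H-chromen-3-ol | COc1ccc(Br)c2c1C[C@@H](O)C(C)(C)O2 | intermediate
8 | 4-(methoxymethoxy)benzaldehyde | COCOc1ccc(C=O)cc1 | starting material
9 | diethyl {2-[methoxy(methyl)amino]-2-oxoethyl}phosphonate | CCOP(=O)(CC(=O)N(C)OC)OCC | starting material
10 | (2E)-N-methoxy-3-[4-(methoxymethoxy)phenyl]-N-methylprop-2-enamide | COCOc1ccc(/C=C/C(=O)N(C)OC)cc1 | intermediate
11 | lithium (3R)-8-lithio-5-methoxy-2,2-dimethyl-3,4-dihydro-2H-chromen-3-olate, the dilithio species (not isolated) | COc1ccc([Li])c2c1C[C@@H](O[Li])C(C)(C)O2 | intermediate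
12 | dilithium (3R)-8-{(2E)-1-[methoxy(methyl)amino]-3-[4-(methoxymethoxy)phenyl]-1-oxidoprop-2-en-1-yl}-5-methoxy-2,2-dimethyl-3,4-dihydro-2H-chromen-3-olate, the tetrahedral adduct, both epimers at the new carbinol carbon (not isolated) | COc1ccc(C(O[Li])(N(C)OC)/C=C/c3ccc(OCOC)cc3)c2c1C[C@@H](O[Li])C(C)(C)O2 | intermediate
13 | (2E)-1-[(3R)-3-hydroxy-5-methoxy-2,2-dimethyl-3,4-dihydro-2H-chromen-8-yl]-3-[4-(methoxymethoxy)phenyl]prop-2-en-1-one | COc1ccc(C(=O)/C=C/c3ccc(OCOC)cc3)c2c1C[C@@H](O)C(C)(C)O2 | intermediate
14 | (2E)-1-[(3R)-3-hydroxy-5-methoxy-2,2-dimethyl-3,4-dihydro-2H-chromen-8-yl]-3-(4-hydroxyphenyl)prop-2-en-1-one | COc1ccc(C(=O)/C=C/c2ccc(O)cc2)c2c1C[C@@H](O)C(C)(C)O2 | target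

**Totals and risks**

Total step count: 6. Longest linear sequence: 5 steps (steps 1, 2, 3, 5, 6); step 4 is a one-step side branch.

Steps most likely to fail, in order of risk:

1. Step 1. The C–C bond formation at the crowded ortho carbon between hydroxyl and methoxy may be sluggish, so that acid-promoted self-condensation of the enal or incomplete cycloreversion of the borinine lowers conversion. Fallback (sets out from 1, returns at 5): O-alkylation of 1 with 3-chloro-3-methylbut-1-yne (K2CO3, KI cat., acetone, reflux) should give the aryl propargyl ether 1-bromo-4-methoxy-2-[(2-methylbut-3-yn-2-yl)oxy]benzene F1. Heating F1 in N,N-diethylaniline at about 190 °C should trigger an aromatic propargyl Claisen rearrangement to the only free ortho carbon and tautomerisation to the allenylphenol 6-bromo-3-methoxy-2-(3-methylbuta-1,2-dien-1-yl)phenol F2 (not isolated). A 1,5-hydrogen shift then leads to the same ortho-quinone methide 4, which electrocyclises to 5.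

2. Step 5. Bromine–lithium exchange next to a lithium alkoxide may be incomplete, the aryllithium may be quenched by adventitious proton sources, or conjugate addition to the cinnamoyl amide may compete with carbonyl addition. Fallback (sets out from 7, returns at 13): Stille coupling of 7 with tributyl(1-ethoxyvinyl)stannane [Pd(PPh3)4, toluene, 100 °C], which tolerates the free hydroxyl, should give the enol ether (3R)-8-(1-ethoxyethenyl)-5-methoxy-2,2-dimethyl-3,4-dihydro-2H-chromen-3-ol F3. Brief hydrolysis (1 M HCl, THF, rt) should give the methyl ketone 1-[(3R)-3-hydroxy-5-methoxy-2,2-dimethyl-3,4-dihydro-2H-chromen-8-yl]ethan-1-one F4. Claisen–Schmidt condensation of F4 with aldehyde 8 (KOH, EtOH, rt) should then give the E enone 13.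

3. Step 3. The electron-rich benzylic epoxide may ionise and rearrange during isolation or in contact with the Lewis-acidic reagent, hydride may attack with poor regiocontrol, or partial reductive loss of bromine may occur. Fallback (sets out from 6, returns at 7): the rearrangement is driven to completion on purpose as a Meinwald rearrangement (ZnI2 cat., CH2Cl2, rt; benzylic C4–O cleavage and 1,2-hydride shift) to the ketone 8-bromo-5-methoxy-2,2-dimethyl-2H-chromen-3(4H)-one F5. Corey–Bakshi–Shibata reduction of F5 with (S)-2-methyl-CBS-oxazaborolidine and BH3·SMe2 (THF, −20 °C), with the quaternary C2 acting as the large group, should return 7 with the R configuration; in this variant the stereocentre is set by the reduction catalyst and not by the epoxidation.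

**Further compounds**

F1 | step 1 | 1-bromo-4-methoxy-2-[(2-methylbut-3-yn-2-yl)oxy]benzene | COc1ccc(Br)c(OC(C)(C)C#C)c1
F2 | step 1 | 6-bromo-3-methoxy-2-(3-methylbuta-1,2-dien-1-yl)phenol | COc1ccc(Br)c(O)c1C=C=C(C)C
F3 | step 5 | (3R)-8-(1-ethoxyethenyl)-5-methoxy-2,2-dimethyl-3,4-dihydro-2H-chromen-3-ol | COc1ccc(C(=C)OCC)c2c1C[C@@H](O)C(C)(C)O2
F4 | step 5 | 1-[(3R)-3-hydroxy-5-methoxy-2,2-dimethyl-3,4-dihydro-2H-chromen-8-yl]ethan-1-one | COc1ccc(C(C)=O)c2c1C[C@@H](O)C(C)(C)O2
F5 | step 3 | 8-bromo-5-methoxy-2,2-dimethyl-2H-chromen-3(4H)-one | COc1ccc(Br)c2c1CC(=O)C(C)(C)O2
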